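**Retrosynthetic overview**
1. Last operations: the C4–C5 oxirane comes from peripheral epoxidation of an (E)-C4=C5 alkene, and the C1 ketone from a C1 carbinol.
2. Key disconnection: C7–C8 and O–C10 are cut together, which leads to an acyclic β,γ-epoxy aldehyde tethered to a 3-(chloromethyl)-4-tigloyloxy-butenolide. A divalent-chromium allylation closes the ten-membered carbocycle, the tiglate moves from O7 to O8, and O7 opens the C1–C10 oxirane to give the tetrahydrofuran.
3. Enabling feature: the spiro carbon C7 carries the ring oxygen next to the acylated C8 carbinol and bears the C11=C13 methylene of the lactone (a γ-oxyallyl-metal plus aldehyde pattern). That oxygen is 1,4 to C10, whose neighbour C1 is oxygenated (a 5-exo epoxide-opening pattern), inside the 11-oxabicyclo[6.2.1]undecane made of the tetrahydrofuran and the ten-membered carbocycle.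
4. The butenolide (a tetronic acid) comes from Dieckmann closure of an (R)-α-acetoxy ester, with C13 added by Mannich aminomethylation. C6 is set by a ketoreductase and relayed to C7, C8, C4 and C5; the C1/C10 oxirane is set by a hydroxyl-directed catalytic epoxidation.
5. The chain comes from two zirconium-catalysed carboaluminations and one Negishi coupling. Ring order: butenolide, then ten-membered carbocycle and tetrahydrofuran in one step, then oxirane.

Key step: step 12

Remark: germacrane numbering is used for the target atoms (C1 ketone, C4/C5 oxirane, C6 lactone CH–O, C7 spiro carbon, C8 tiglate carbinol, C10 methyl-bearing ether carbon, C11=C13 methylene, C12 lactone carbonyl); it is assumed that the enzyme of step 5 and the ligand enantiomer of step 10 can be chosen in the sense that gives the stated configurations.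

**Step 1**
Reactants: 1 tert-butyl(but-3-yn-1-yloxy)dimethylsilane
Product: 3 tert-butyl{[(3E)-4-iodo-3-methylbut-3-en-1-yl]oxy}dimethylsilane, via alkenylalane 2 (not isolated)
Conditions: Me3Al, Cp2ZrCl2 (cat.), CH2Cl2, 0 to 23 °C; then I2, THF, −30 °C
Reagents that add atoms: trimethylaluminium C[Al](C)C; iodine II
Why: Zirconium-catalysed syn-carboalumination of the terminal alkyne (Negishi carboalumination) puts methyl on the internal carbon and aluminium on the terminus, and iodinolysis with retention should give the (E)-iodoalkene (C8–C9–C10(Me)=C1).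

**Step 2**
Reactants: 3 tert-butyl{[(3E)-4-iodo-3-methylbut-3-en-1-yl]oxy}dimethylsilane; 4 (4-bromobut-1-yn-1-yl)trimethylsilane
Product: 6 tert-butyldimethyl{[(3E)-3-methyl-8-(trimethylsilyl)oct-3-en-7-yn-1-yl]oxy}silane, via alkylzinc bromide 5 (not isolated)
Conditions: 4, Zn, LiCl, THF, 40 °C; then 3, Pd(PPh3)4 (5 mol %), THF, 23 °C
Reagents that add atoms: none
Why: Negishi coupling of the primary alkylzinc bromide with the alkenyl iodide on zerovalent palladium should form C1–C2 with retention of the (E)-geometry and leave both silyl groups untouched.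

**Step 3**
Reactants: 6 tert-butyldimethyl{[(3E)-3-methyl-8-(trimethylsilyl)oct-3-en-7-yn-1-yl]oxy}silane
Product: 7 tert-butyldimethyl{[(3E)-3-methyloct-3-en-7-yn-1-yl]oxy}silane
Conditions: K2CO3, MeOH, 23 °C
Reagents that add atoms: none
Why: Base-mediated methanolysis (protiodesilylation) cleaves only the alkynyl C–Si bond and should spare the alkyl silyl ether.

**Step 4**
Reactants: 7 tert-butyldimethyl{[(3E)-3-methyloct-3-en-7-yn-1-yl]oxy}silane
Product: 9 methyl (3E,7E)-10-{[tert-butyl(dimethyl)silyl]oxy}-4,8-dimethyl-2-oxodeca-3,7-dienoate, via dienylalane 8 (not isolated)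
Conditions: Me3Al, Cp2ZrCl2 (cat.), CH2Cl2, 23 °C; then cannulated into ClC(O)CO2Me, CH2Cl2, −30 °C
Reagents that add atoms: trimethylaluminium C[Al](C)C; methyl chlorooxoacetate COC(=O)C(Cl)=O
Why: A second syn-carboalumination sets the (E)-trisubstituted C4=C5 alkene, and acylation of the alkenylalane by the acid chloride with retention should give the β,γ-unsaturated α-keto ester (C6, C7).

**Step 5**
Reactants: 9 methyl (3E,7E)-10-{[tert-butyl(dimethyl)silyl]oxy}-4,8-dimethyl-2-oxodeca-3,7-dienoate
Product: 10 methyl (2R,3E,7E)-10-{[tert-butyl(dimethyl)silyl]oxy}-2-hydroxy-4,8-dimethyldeca-3,7-dienoate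
Conditions: (R)-selective ketoreductase, NADP+ (cat.), i-PrOH, phosphate buffer pH 7, DMSO (10%), 30 °C
Reagents that add atoms: none
Why: Enzymatic carbonyl reduction by an NADPH-dependent ketoreductase (alcohol dehydrogenase class) should deliver hydride to one face of the activated α-keto ester and set C6 as (R), the stereocentre from which C7, C8, C4 and C5 are later relayed.

**Step 6**
Reactants: 10 methyl (2R,3E,7E)-10-{[tert-butyl(dimethyl)silyl]oxy}-2-hydroxy-4,8-dimethyldeca-3,7-dienoate
Product: 11 methyl (2R,3E,7E)-2-acetoxy-10-{[tert-butyl(dimethyl)silyl]oxy}-4,8-dimethyldeca-3,7-dienoate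
Conditions: Ac2O, pyridine, DMAP (cat.), CH2Cl2, 0 °C
Reagents that add atoms: acetic anhydride CC(=O)OC(C)=O
Why: Standard acylation of the secondary alcohol brings in the two carbons C11 and C12 of the lactone without touching C6.

**Step 7**
Reactants: 11 methyl (2R,3E,7E)-2-acetoxy-10-{[tert-butyl(dimethyl)silyl]oxy}-4,8-dimethyldeca-3,7-dienoate
Product: 13 (5R)-5-[(1E,5E)-8-{[tert-butyl(dimethyl)silyl]oxy}-2,6-dimethylocta-1,5-dien-1-yl]-3-[(dimethylamino)methyl]-4-hydroxyfuran-2(5H)-one, via lithium tetronate 12 (not isolated)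
Conditions: LiN(SiMe3)2 (2.3 equiv), THF, −78 to −20 °C; then [Me2N=CH2]I (1.1 equiv), −20 to 0 °C
Reagents that add atoms: N,N-dimethylmethyleneiminium iodide C[N+](C)=C.[I-]
Why: Dieckmann condensation of the acetate enolate onto the methyl ester should close the tetronate ring, whose nucleophilic C11 is then aminomethylated by the iminium salt (Mannich reaction) to bring in C13, the C6 stereocentre staying untouched as long as the acetate is deprotonated faster than C6–H.

**Step 8**
Reactants: 13 (5R)-5-[(1E,5E)-8-{[tert-butyl(dimethyl)silyl]oxy}-2,6-dimethylocta-1,5-dien-1-yl]-3-[(dimethylamino)methyl]-4-hydroxyfuran-2(5H)-one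
Product: 15 (2R)-2-[(1E,5E)-8-{[tert-butyl(dimethyl)silyl]oxy}-2,6-dimethylocta-1,5-dien-1-yl]-4-(chloromethyl)-5-oxo-2,5-dihydrofuran-3-yl (2E)-2-methylbut-2-enoate, via O-tigloyl Mannich base 14 (not isolated)
Conditions: (E)-MeCH=C(Me)COCl (1.05 equiv), i-Pr2NEt, CH2Cl2, −40 °C; then ClCO2Et (1.5 equiv), 0 to 23 °C
Reagents that add atoms: (2E)-2-methylbut-2-enoyl chloride C/C=C(\C)C(Cl)=O; ethyl chloroformate CCOC(Cl)=O
Why: O-Acylation of the tetronic acid gives the enol tiglate, and N-acylation of the allylic dimethylamine by the chloroformate should trigger chloride displacement at C13 (von Braun-type dealkylation of a Mannich base) to give the allylic chloride.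

**Step 9**
Reactants: 15 (2R)-2-[(1E,5E)-8-{[tert-butyl(dimethyl)silyl]oxy}-2,6-dimethylocta-1,5-dien-1-yl]-4-(chloromethyl)-5-oxo-2,5-dihydrofuran-3-yl (2E)-2-methylbut-2-enoate
Product: 16 (2R)-4-(chloromethyl)-2-[(1E,5E)-8-hydroxy-2,6-dimethylocta-1,5-dien-1-yl]-5-oxo-2,5-dihydrofuran-3-yl (2E)-2-methylbut-2-enoate
Conditions: HF (48% aq.), MeCN, 0 °C
Reagents that add atoms: none
Why: Acidic fluoride cleaves the primary silyl ether without a nucleophilic base that could attack the allylic chloride or the enol ester.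

**Step 10**
Reactants: 16 (2R)-4-(chloromethyl)-2-[(1E,5E)-8-hydroxy-2,6-dimethylocta-1,5-dien-1-yl]-5-oxo-2,5-dihydrofuran-3-yl (2E)-2-methylbut-2-enoate
Product: 17 (2R)-4-(chloromethyl)-2-{(1E)-4-[(2S,3S)-3-(2-hydroxyethyl)-3-methyloxiran-2-yl]-2-methylbut-1-en-1-yl}-5-oxo-2,5-dihydrofuran-3-yl (2E)-2-methylbut-2-enoate
Conditions: VO(Oi-Pr)3 (2 mol %), C2-symmetric chiral bis-hydroxamic acid ligand (3 mol %), cumene hydroperoxide, toluene, 0 °C
Reagents that add atoms: cumene hydroperoxide CC(C)(OO)c1ccccc1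
Why: Vanadium-catalysed hydroxyl-directed asymmetric epoxidation of the homoallylic alcohol should oxidise only the C1=C10 alkene next to the coordinating hydroxyl, the chiral ligand setting the (1S,10S) trans-oxirane by reagent control.

**Step 11**
Reactants: 17 (2R)-4-(chloromethyl)-2-{(1E)-4-[(2S,3S)-3-(2-hydroxyethyl)-3-methyloxiran-2-yl]-2-methylbut-1-en-1-yl}-5-oxo-2,5-dihydrofuran-3-yl (2E)-2-methylbut-2-enoate
Product: 18 (2R)-4-(chloromethyl)-2-{(1E)-2-methyl-4-[(2S,3S)-3-methyl-3-(2-oxoethyl)oxiran-2-yl]but-1-en-1-yl}-5-oxo-2,5-dihydrofuran-3-yl (2E)-2-methylbut-2-enoate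
Conditions: Dess–Martin periodinane, NaHCO3, CH2Cl2, 0 °C; used at once
Reagents that add atoms: none
Why: Dess–Martin oxidation under buffered, non-basic conditions should give the sensitive β,γ-epoxy aldehyde without β-elimination.

**Step 12**
Reactants: 18 (2R)-4-(chloromethyl)-2-{(1E)-2-methyl-4-[(2S,3S)-3-methyl-3-(2-oxoethyl)oxiran-2-yl]but-1-en-1-yl}-5-oxo-2,5-dihydrofuran-3-yl (2E)-2-methylbut-2-enoate
Product: 21 (1S,6R,7S,8S,10R)-7,10-epoxy-1-hydroxy-8-[(2E)-2-methylbut-2-enoyloxy]germacra-4(E),11(13)-dien-12,6-olide, via chromium alkoxide 19 (not isolated), via hydroxy tiglate 20 (not isolated)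
Conditions: CrCl2 (10 equiv), LiI (0.5 equiv), THF, 2 mM (slow addition of 18), 23 °C; then H2O (10 equiv), camphorsulfonic acid (0.3 equiv), 23 °C, same flask
Reagents that add atoms: none
Why: Divalent chromium turns the allylic chloride (through the iodide) into a 2-carbonyl-substituted γ-acyloxyallyl chromium species that adds through its oxygen-bearing γ-carbon C7 to the C8 aldehyde (Nozaki–Hiyama–Kishi-type Barbier allylation, the reaction type that closes ten-membered germacranolide rings from 2-(halomethyl)enoates and gives 1,2-diol monoesters from γ-acyloxyallyl halides); this forms C7–C8, closes the ten-membered carbocycle by intramolecular SE2' carbonyl addition and creates the C11=C13 methylene. The tiglate then shifts from the tertiary O7 to the new secondary O8 through a five-membered orthoester (1,2-acyl migration), and the freed tertiary hydroxyl opens the C1–C10 oxirane at its tertiary carbon C10 (acid-catalysed 5-exo-tet epoxide opening), which forms O–C10 and closes the tetrahydrofuran. C7 is controlled by C6, because the aldehyde should add to the face of the planar butenolide anti to C5 (trans-fused lactone); C8 is controlled relative to C7 by the closed chair-like six-membered transition state, in which the ring-fixed allyl geometry (O-acyl cis to the CH2Cr terminus) places O7 and O8 syn; C10 is controlled by inversion at the (S)-configured oxirane carbon and is the only configuration the six-carbon bridge C1–C6 permits. The step needs γ- over α-regioselectivity (2-carbonyl allylchromium reagents react at the substituted terminus), ring closure over oligomerisation (slow addition at high dilution, three rigid units in the chain) and attack of O7 instead of O8 on the oxirane (5-exo against 4-exo, and the acyl shift caps O8).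

**Step 13**
Reactants: 21 (1S,6R,7S,8S,10R)-7,10-epoxy-1-hydroxy-8-[(2E)-2-methylbut-2-enoyloxy]germacra-4(E),11(13)-dien-12,6-olide
Product: 22 (6R,7S,8S,10R)-7,10-epoxy-8-[(2E)-2-methylbut-2-enoyloxy]-1-oxogermacra-4(E),11(13)-dien-12,6-olide
Conditions: Dess–Martin periodinane, NaHCO3, CH2Cl2, 23 °C
Reagents that add atoms: none
Why: Dess–Martin oxidation of the only free hydroxyl gives the C1 ketone, which cannot enolise towards the quaternary C10.

**Step 14**
Reactants: 22 (6R,7S,8S,10R)-7,10-epoxy-8-[(2E)-2-methylbut-2-enoyloxy]-1-oxogermacra-4(E),11(13)-dien-12,6-olide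
Product: 23 (4R,5R,6R,7S,8S,10R)-4,5:7,10-diepoxy-8-[(2E)-2-methylbut-2-enoyloxy]-1-oxogermacr-11(13)-en-12,6-olide
Conditions: dimethyldioxirane, acetone/CH2Cl2, −20 to 0 °C
Reagents that add atoms: dimethyldioxirane CC1(C)OO1
Why: Electrophilic epoxidation by the dioxirane should select the only electron-rich alkene (methylene lactone and tiglate are electron-poor) and attack the exposed peripheral face of the (E)-C4=C5 bond, anti to the ring atom C7, which sets C4 and C5 as (R,R) by substrate control from C6.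

**Compound list**
1 | tert-butyl(but-3-yn-1-yloxy)dimethylsilane | C#CCCO[Si](C)(C)C(C)(C)C | starting material
2 | [(1E)-4-{[tert-butyl(dimethyl)silyl]oxy}-2-methylbut-1-en-1-yl]dimethylalane | C[Al](C)/C=C(\C)CCO[Si](C)(C)C(C)(C)C | intermediate
3 | tert-butyl{[(3E)-4-iodo-3-methylbut-3-en-1-yl]oxy}dimethylsilane | I/C=C(\C)CCO[Si](C)(C)C(C)(C)C | intermediate
4 | (4-bromobut-1-yn-1-yl)trimethylsilane | BrCCC#C[Si](C)(C)C | starting material
5 | bromo[4-(trimethylsilyl)but-3-yn-1-yl]zinc | Br[Zn]CCC#C[Si](C)(C)C | intermediate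
6 | tert-butyldimethyl{[(3E)-3-methyl-8-(trimethylsilyl)oct-3-en-7-yn-1-yl]oxy}silane | C[Si](C)(C)C#CCC/C=C(\C)CCO[Si](C)(C)C(C)(C)C | intermediate
7 | tert-butyldimethyl{[(3E)-3-methyloct-3-en-7-yn-1-yl]oxy}silane | C#CCC/C=C(\C)CCO[Si](C)(C)C(C)(C)C | intermediate
8 | [(1E,5E)-8-{[tert-butyl(dimethyl)silyl]oxy}-2,6-dimethylocta-1,5-dien-1-yl]dimethylalane | C[Al](C)/C=C(\C)CC/C=C(\C)CCO[Si](C)(C)C(C)(C)C | intermediate
9 | methyl (3E,7E)-10-{[tert-butyl(dimethyl)silyl]oxy}-4,8-dimethyl-2-oxodeca-3,7-dienoate | COC(=O)C(=O)/C=C(\C)CC/C=C(\C)CCO[Si](C)(C)C(C)(C)C | intermediate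
10 | methyl (2R,3E,7E)-10-{[tert-butyl(dimethyl)silyl]oxy}-2-hydroxy-4,8-dimethyldeca-3,7-dienoate | COC(=O)[C@H](O)/C=C(\C)CC/C=C(\C)CCO[Si](C)(C)C(C)(C)C | intermediate
11 | methyl (2R,3E,7E)-2-acetoxy-10-{[tert-butyl(dimethyl)silyl]oxy}-4,8-dimethyldeca-3,7-dienoate | COC(=O)[C@H](OC(C)=O)/C=C(\C)CC/C=C(\C)CCO[Si](C)(C)C(C)(C)C | intermediate
12 | lithium (5R)-5-[(1E,5E)-8-{[tert-butyl(dimethyl)silyl]oxy}-2,6-dimethylocta-1,5-dien-1-yl]-2-oxo-2,5-dihydrofuran-4-olate | O=C1C=C([O-])[C@@H](/C=C(\C)CC/C=C(\C)CCO[Si](C)(C)C(C)(C)C)O1.[Li+] | intermediate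
13 | (5R)-5-[(1E,5E)-8-{[tert-butyl(dimethyl)silyl]oxy}-2,6-dimethylocta-1,5-dien-1-yl]-3-[(dimethylamino)methyl]-4-hydroxyfuran-2(5H)-one | CN(C)CC1=C(O)[C@@H](/C=C(\C)CC/C=C(\C)CCO[Si](C)(C)C(C)(C)C)OC1=O | intermediate
14 | (2R)-2-[(1E,5E)-8-{[tert-butyl(dimethyl)silyl]oxy}-2,6-dimethylocta-1,5-dien-1-yl]-4-[(dimethylamino)methyl]-5-oxo-2,5-dihydrofuran-3-yl (2E)-2-methylbut-2-enoate | CN(C)CC1=C(OC(=O)/C(C)=C/C)[C@@H](/C=C(\C)CC/C=C(\C)CCO[Si](C)(C)C(C)(C)C)OC1=O | intermediate
15 | (2R)-2-[(1E,5E)-8-{[tert-butyl(dimethyl)silyl]oxy}-2,6-dimethylocta-1,5-dien-1-yl]-4-(chloromethyl)-5-oxo-2,5-dihydrofuran-3-yl (2E)-2-methylbut-2-enoate | ClCC1=C(OC(=O)/C(C)=C/C)[C@@H](/C=C(\C)CC/C=C(\C)CCO[Si](C)(C)C(C)(C)C)OC1=O | intermediate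
16 | (2R)-4-(chloromethyl)-2-[(1E,5E)-8-hydroxy-2,6-dimethylocta-1,5-dien-1-yl]-5-oxo-2,5-dihydrofuran-3-yl (2E)-2-methylbut-2-enoate | ClCC1=C(OC(=O)/C(C)=C/C)[C@@H](/C=C(\C)CC/C=C(\C)CCO)OC1=O | intermediate
17 | (2R)-4-(chloromethyl)-2-{(1E)-4-[(2S,3S)-3-(2-hydroxyethyl)-3-methyloxiran-2-yl]-2-methylbut-1-en-1-yl}-5-oxo-2,5-dihydrofuran-3-yl (2E)-2-methylbut-2-enoate | ClCC1=C(OC(=O)/C(C)=C/C)[C@@H](/C=C(\C)CC[C@@H]2O[C@@]2(C)CCO)OC1=O | intermediate
18 | (2R)-4-(chloromethyl)-2-{(1E)-2-methyl-4-[(2S,3S)-3-methyl-3-(2-oxoethyl)oxiran-2-yl]but-1-en-1-yl}-5-oxo-2,5-dihydrofuran-3-yl (2E)-2-methylbut-2-enoate | ClCC1=C(OC(=O)/C(C)=C/C)[C@@H](/C=C(\C)CC[C@@H]2O[C@@]2(C)CC=O)OC1=O | intermediate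
19 | dichlorochromium O8-alkoxide of (1S,6R,7S,8S,10S)-1,10-epoxy-8-hydroxy-7-[(2E)-2-methylbut-2-enoyloxy]germacra-4(E),11(13)-dien-12,6-olide | C=C1C(=O)O[C@@H]2/C=C(\C)CC[C@@H]3O[C@@]3(C)C[C@H](O[Cr](Cl)Cl)[C@@]12OC(=O)/C(C)=C/C | intermediate
20 | (1S,6R,7S,8S,10S)-1,10-epoxy-7-hydroxy-8-[(2E)-2-methylbut-2-enoyloxy]germacra-4(E),11(13)-dien-12,6-olide | C=C1C(=O)O[C@@H]2/C=C(\C)CC[C@@H]3O[C@@]3(C)C[C@H](OC(=O)/C(C)=C/C)[C@@]12O | intermediate
21 | (1S,6R,7S,8S,10R)-7,10-epoxy-1-hydroxy-8-[(2E)-2-methylbut-2-enoyloxy]germacra-4(E),11(13)-dien-12,6-olide | C=C1C(=O)O[C@@H]2/C=C(\C)CC[C@H](O)[C@@]3(C)C[C@H](OC(=O)/C(C)=C/C)[C@@]12O3 | intermediate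
22 | (6R,7S,8S,10R)-7,10-epoxy-8-[(2E)-2-methylbut-2-enoyloxy]-1-oxogermacra-4(E),11(13)-dien-12,6-olide | C=C1C(=O)O[C@@H]2/C=C(\C)CCC(=O)[C@@]3(C)C[C@H](OC(=O)/C(C)=C/C)[C@@]12O3 | intermediate
23 | (4R,5R,6R,7S,8S,10R)-4,5:7,10-diepoxy-8-[(2E)-2-methylbut-2-enoyloxy]-1-oxogermacr-11(13)-en-12,6-olide | C=C1C(=O)O[C@@H]2[C@H]3O[C@]3(C)CCC(=O)[C@@]3(C)C[C@H](OC(=O)/C(C)=C/C)[C@@]12O3 | target

Total step count: 14. Longest linear sequence: 14 steps (from 1).

**Steps most likely to fail**

Step 12. Several processes can divert the cascade: oligomerisation or ring closure through the CH2 terminus of the allyl unit, β-elimination of the epoxy aldehyde on the Lewis-acidic trivalent chromium salts, opening of the oxirane before the tiglate has moved, and the wrong face or epimer in the macrocyclic transition state. The fallback separates ether formation from ring closure and replaces the oxirane by the alkene. It sets out from 16: Dess–Martin oxidation gives the dienal F1, and the same CrCl2/LiI ring closure on this less fragile substrate, followed by imidazole to complete the acyl shift, gives the hydroxy tiglate triene F2. Pyridinium chlorochromate then effects oxidative cyclisation of the tertiary bishomoallylic alcohol onto the C1=C10 alkene (hexavalent-chromium oxidative cyclisation of 4-penten-1-ol-type alcohols). This forms O–C10 and the C1 ketone together, and the route is rejoined at 22.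

Step 7. Deprotonation at C6 (allylic and α to the ester) can compete with enolisation of the acetate, which would cause racemisation or a 1,2-acyl shift to carbon. The Mannich base can also lose amine and be captured by a second tetronate. The fallback makes the enolate regiospecifically by metal insertion instead of deprotonation. It sets out from 10: acylation with bromoacetyl bromide and pyridine gives the bromoacetate F3. Zinc insertion (activated Zn, THF, 40 °C) gives the Reformatsky enolate, which closes onto the methyl ester; the zinc tetronate is quenched in the same flask with the iminium iodide, and the route is rejoined at 13.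

Step 14. Facial selectivity may be poor or reversed if the bridged ring exposes the inner face of the alkene. The fallback delivers the oxygen to the face opposite to that attacked by an electrophile. It sets out from 22: N-bromosuccinimide in wet THF gives the bromohydrin F4 (bromonium on the exposed face, water anti at the tertiary C4). K2CO3 in acetone then closes the oxirane with inversion at C5, and the route is rejoined at 23.

**Further compounds**
F1 | step 12 | (2R)-4-(chloromethyl)-2-[(1E,5E)-2,6-dimethyl-8-oxoocta-1,5-dien-1-yl]-5-oxo-2,5-dihydrofuran-3-yl (2E)-2-methylbut-2-enoate | ClCC1=C(OC(=O)/C(C)=C/C)[C@@H](/C=C(\C)CC/C=C(\C)CC=O)OC1=O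
F2 | step 12 | (6R,7S,8S)-7-hydroxy-8-[(2E)-2-methylbut-2-enoyloxy]germacra-1(10)E,4E,11(13)-trien-12,6-olide | C=C1C(=O)O[C@@H]2/C=C(\C)CC/C=C(\C)C[C@H](OC(=O)/C(C)=C/C)[C@@]12O
F3 | step 7 | methyl (2R,3E,7E)-2-(bromoacetoxy)-10-{[tert-butyl(dimethyl)silyl]oxy}-4,8-dimethyldeca-3,7-dienoate | COC(=O)[C@H](OC(=O)CBr)/C=C(\C)CC/C=C(\C)CCO[Si](C)(C)C(C)(C)C
F4 | step 14 | (4R,5S,6S,7S,8S,10R)-5-bromo-7,10-epoxy-4-hydroxy-8-[(2E)-2-methylbut-2-enoyloxy]-1-oxogermacr-11(13)-en-12,6-olide | C=C1C(=O)O[C@@H]2[C@H](Br)[C@@](O)(C)CCC(=O)[C@@]3(C)C[C@H](OC(=O)/C(C)=C/C)[C@@]12O3
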